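Readings and results come from a simulation with made-up constants, and the scatter is random.

This reaction is slow at its end, and the set-ups differ in how much time they leave for that last stretch.

| setting | delta | theta | Thursday's | Saturday's | Tuesday's | Monday's |
|---|---|---|---|---|---|---|
| starting material | 1 mM | 1 mM | 1.0 mM (fed, over 12.0 min) | 1.0 mM | 1.0 mM | 1.0 mM |
| second substrate | 0.70 equiv | 0.70 equiv | 0.700 equiv | 0.700 equiv | 0.700 equiv (fed, over 12.0 min) | 0.700 equiv |
| enzyme | 0.01 mol% | 0.01 mol% | 0.01 mol% | 0.01 mol% | 0.01 mol% | 0.01 mol% |
| impurity | 0.038 µM | 0.076 µM | 0.038 µM | 0.038 µM | 0.038 µM | 0.038 µM |
| remark | run made earlier | run made earlier | a stirred flask in which starting material is dosed at a steady rate over 12.0 min without added volume, worked up at 15 min | one stirred flow tank at steady state, fed with the mixture as stated, mean residence time 15 min | all but second substrate at the start; second substrate goes in evenly over 12.0 min, the run ends at 15 min | everything together in a closed stirred flask, run for 15 min |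
| time |  |  | 15 min |  | 15 min | 15 min |

delta run (percent of the starting material charged)

| time / min | product / % | starting material / % |
|---|---|---|
| 0.667 | 18.8 | 80.8 |
| 1.33 | 30.1 | 69.9 |
| 2.00 | 38.9 | 61.0 |
| 3.00 | 47.9 | 51.9 |
| 5.00 | 58.7 | 41.3 |
| 10.0 | 67.5 | 32.8 |

theta run (percent of the starting material charged)

| time / s | product / % | starting material / % |
|---|---|---|
| 10.0 | 3.2 | 95.2 |
| 20.0 | 5.9 | 93.9 |
| 30.0 | 9.1 | 91.7 |
| 50.0 | 11.1 | 88.1 |
| 60.0 | 13.0 | 86.6 |
| 90.0 | 17.4 | 82.8 |

(scatter of a reading: 0.5 percentage points)

- the stated concentrations are those of everything mixed, before any reaction; amounts are the same in each set-up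
- what was read earlier has a scatter of 0.5 percentage points, one standard deviation
- the feed brings no volume worth counting
- the earlier runs were made in a closed, stirred flask

- the set-up with the highest amount of product at the outlet or at the end, in percent of the starting material put in ("none" if the first two lie within 2 percentage points) (Thursday's / Saturday's / Tuesday's / Monday's / none)
- amount of product at the outlet or at the end, in percent of the starting material put in, Thursday's
- amount of product at the outlet or at the end, in percent of the starting material put in, Saturday's
- amount of product at the outlet or at the end, in percent of the starting material put in, Tuesday's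
- amount of product at the outlet or at the end, in percent of the starting material put in, Monday's

Where does product stop? In delta, product and starting material together stay close to the charge, so second substrate at 0.700 equiv is the limiting reagent, less than the starting material. The ceiling is therefore 70.0 % of the charge. The set-ups carry delta's impurity, 0.038 µM, so delta is our yardstick, not theta.

How fast is the ceiling approached? Call the gap the ceiling minus the product. In delta it falls from 11 percentage points at 5.00 min to 2.5 points at 10.0 min, while starting material falls by a smaller ratio. So we treat the gap as pseudo-first-order and read the tail rate κ = 0.302 min⁻¹, the rate of closing per unit of gap late in delta. This is a reading, and it gives a gap half-life of 2.30 min.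

How much tail does each set-up get? Monday's runs 5.00 min past delta's last reading, and by κ we reckon a gap of 0.55 points and product of 69.4 %. In Saturday's tank, we take the gap as the ceiling divided by one plus κ times the residence time, 13 points, so we reckon product of 57.0 %. In Tuesday's, we take the gap during the feed as roughly feed rate over κ, 19 points. The 3.00 min after the feed are 1.31 half-lives and by κ keep a factor 0.404 of it, so we reckon product of 62.3 %. Thursday's has the same tail after its feed, and to come within 2 points of our Monday's figure it needs a gap under 6.3 points at the end of that feed, about a third of our Tuesday's figure. At that moment its starting material has on average been in the flask for half the feed, and delta's gap carried by κ to that age is 8.4 points, more than that need. We therefore choose Monday's.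

The forecast also names Monday's, with 69.2 %, 65.5 % for Thursday's, 57.5 % for Saturday's and 63.5 % for Tuesday's, which stands above our Tuesday's figure; of the two feeds it says “either feed loses time”.

The flask gives Monday's: 69.2 % there, 65.1 % for Thursday's, 57.8 % for Saturday's and 63.8 % for Tuesday's.

    second substrate + starting complex ⇌ ternary complex (K = 64000 M⁻¹, k = 8.60 × 10⁵ M⁻¹ s⁻¹)
    enzyme + impurity → spent catalyst (k = 9.30 × 10⁶ M⁻¹ s⁻¹)
    ternary complex → enzyme + product (k = 360 s⁻¹)
    starting material + enzyme ⇌ starting complex (K = 470 M⁻¹, k = 5.70 × 10⁵ M⁻¹ s⁻¹)
    second substrate ⇌ dormant form (K = 0.520, k = 0.0280 s⁻¹)

Tuesday's held 55.1 % product at 12.0 min, a gap of 15 points rather than our rough 19 points. The factor 0.404 carries that gap to product of 64.0 %, against the 63.8 % found. Thursday's held 58.7 % at the end of its feed, and the same factor gives 65.4 %, against the 65.1 % found.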